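## The problem

Lobophynin B is a cembranoid: a 14-membered carbocycle fused through C1 and C2 to a 2,5-dihydrofuran. The numbering used here is C1 (olefinic ring-fusion carbon), C2 (OCH stereocentre), C3=C4(CH3), C5, C6, oxirane C7–C8(CH3), C9, C10, C11=C12(CH3), C13, C14 back to C1, with furan carbons C15 (bearing C17H2OAc) and C16 (OCH2). There are three stereocentres, C2 (R) and the trans-oxirane C7/C8 (R,R). C2 is too far from the oxirane in a flexible ring to control it, so both elements need reagent control, and the two oxirane centres must come together from an E olefin. The tetrasubstituted C1=C15 olefin carries four different carbon substituents (C2, C14, C16, C17) with fixed geometry, and is the hardest constitutional element. The three E-trisubstituted olefins cannot be told apart by an electrophilic oxidant, so the oxirane has to be introduced while a neighbouring hydroxyl still marks C7=C8. Fragile groups are the trisubstituted oxirane (acid, strong hydride), the primary allylic acetate (base, nucleophiles, zerovalent palladium) and the bis-allylic, α-oxygenated C2–H, which is one hydride abstraction or one ionization away from a furan. The feature that opens the molecule is that the C2 oxygen sits next to C1 and cis to C16 across C1=C15: a C2 alkoxide can direct anti-addition of C14 and of a one-carbon electrophile across a C1≡C15 alkyne and then close the five-membered ring.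

## Retrosynthesis

**Acetate and C17 oxygen (32 ⇐ 31 ⇐ 30).** The acetyl C–O bond is cut last, because an allylic acetate would not survive hydride reagents, amide bases or palladium. C17 is carried as a TBDPS ether. A benzyl-type ether was set aside for two reasons: its oxidative removal would endanger the bis-allylic C2–H, and an alkyl ether at propargylic C17 is a leaving group for copper-mediated SN2′ substitution in the key step. The forward steps ask only for buffered fluoride and a mild acylation.

**Ring closure at C5–C6 (30 ⇐ 29 ⇐ 28 ⇐ 27).** The C5–C6 bond is cut, with a phenylsulfonyl group added at C5. This is the only ring bond lying between an allylic carbon (acidified as the sulfone) and a carbinol carbon. The C6 hydroxyl of epoxy alcohol 27 first directs the epoxidation and then, as triflate 28, becomes the leaving group. The macrocycle 30 becomes an open chain with all stereocentres in place. The forward reaction must close a 14-membered ring at high dilution with one equivalent of base, and the sulfone of 29 must leave without moving C3=C4.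

**Oxirane (27 ⇐ 26).** The two C–O bonds of the oxirane are cut back to the E-allylic alcohol 26. Doing this before ring closure is the only way to single out C7=C8. The forward reaction is a Sharpless epoxidation with the D-tartrate ester.

**Sulfone and ordered release of three primary oxygens (26 ⇐ 25 ⇐ 23 ⇐ 22).** The C5–S bond is cut to allylic alcohol 23. C5, C6 and C17 must be unmasked in that order, so 22 carries TES (C5), TBS (C6) and TBDPS (C17), three silyl ethers of graded acid lability. The forward steps need selective desilylations and a clean SN2 displacement by sulfinate.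

**Dihydrofuran from butenolide (22 ⇐ 21 ⇐ 20).** The C16 oxidation level is raised to the lactone 20, because that is what the carboxylation delivers. Full reduction to diol 21 and displacement at primary C16 by the C2 hydroxyl avoids the lactol, which aromatizes easily, and leaves C2 untouched.

**Key disconnection (20 ⇐ 8 + 16 + 17).** C1–C14, C15–C16 and O–C16 are cut together. Butenolide 20 falls into propargylic alcohol 8 (C2–C5 with C15 and C17), Grignard reagent 16 (C6–C14) and carbon dioxide 17. Stepwise olefinations would have to control the geometry of a tetrasubstituted olefin; here the chelate fixes it. The forward reaction needs alkyl delivery to C1, anti geometry, and survival of the C17 oxygen.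

**Propargylic alcohol (8 ⇐ 5 + 7; 5 ⇐ 4 ⇐ 3 ⇐ 2 ⇐ 1; 7 ⇐ 6).** The C1–C2 bond is cut to enal 5 and alkyne 7, joined by catalytic asymmetric alkynylation, which sets C2. Enal 5 comes from prenyl acetate 1 by allylic oxidation (2), silylation (3), deacetylation (4) and oxidation. Alkyne 7 is the silyl ether of propargyl alcohol 6.

**Grignard reagent (16 ⇐ 15 ⇐ 14 ⇐ 13 ⇐ 12 ⇐ 10 ⇐ 9).** The C13–C14 bond is cut. Geraniol 9 supplies C6–C13 with both E olefins. Silylation (10), terminal allylic oxidation (12), methylenation (13), selective hydroboration (14) and bromination (15) add C14 as the halide-bearing carbon.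

## Roads not taken

**Alternative 1:** The cut is the C12–C13 ring bond. Seco compound A1 carries a cyclopropanol at C1 (ring carbons C13, C14) and an E-vinyl iodide at C12. With Pd(OAc)2, a biaryl phosphine and Cs2CO3, zerovalent palladium inserts into C12–I, the cyclopropanol opens by β-carbon elimination to a palladium homoenolate, and reductive elimination forms C12–C13 and the 14-membered 2-silyloxy ketone A2.
- Merits: ring closure and the C1 carbonyl come in one operation, and no activating group has to be removed afterwards. In this respect it is better than the chosen plan, which spends steps on a sulfone and takes risk in putting it in and taking it out.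
- Weak points: A2 still lacks C15, C16, C17 and the tetrasubstituted olefin, which would have to be built on a hindered macrocyclic ketone. C2–H in A2 is α to the ketone and allylic, so carbonate base at coupling temperature and every later basic step threaten C2 and the position of C3=C4. β-Hydride elimination of the homoenolate competes when reductive elimination must close a large ring.
- Comparison: the chosen plan has the complete dihydrofuran, with its olefin geometry secured, before the ring closes, and never exposes C2 to base next to a ketone.

**Alternative 2:** The cut is C8–C9 together with the C8–O bond of the oxirane. The organocerium reagent from dienyl Grignard reagent A4 and CeCl3 adds to the C8 ketone of α-chloro ketone A3, which already holds the dihydrofuran as a C1 enol triflate and C17 as a methyl ester. The alkoxide displaces the C7 chloride with inversion and gives seco-epoxide A5. Hydroboration of the terminal vinyl group and an intramolecular B-alkyl Suzuki coupling with the triflate would then form C1–C14.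
- Merits: two halves of similar size are joined late; the oxirane needs no epoxidation step and no selective deprotection; the Cornforth arrangement (C–Cl anti to C=O, attack past hydrogen) leads to the required trans oxirane; the sp2–sp3 ring closure leaves nothing to remove. It is more convergent than the chosen plan and its ring closure is cleaner.
- Weak points: facial selectivity in additions to α-chloro ketones is lower than with α-chloro aldehydes. A3 is configurationally fragile at C7. The β-keto ester behind its enol triflate has C2–H α to a ketone and allylic, so C2 can racemize. The ester and triflate must survive the organocerium reagent.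
- Comparison: the chosen plan sets both oxirane centres and C2 by catalyst control of known sense, and makes the tetrasubstituted olefin in one three-component reaction.

**Alternative 3:** The cut is C1–C15 on a preformed macrocycle. The 2-bromoallyl ether A6 of the C2 hydroxyl of a macrocyclic C1 ketone is treated with CrCl2 and catalytic NiCl2. The vinylchromium species adds to the ketone (Nozaki–Hiyama–Kishi reaction, 5-exo) to give the fused 3-methylenetetrahydrofuran-4-ol A7. A 1,3-transposition of the tertiary allylic oxygen to C17 would then create C1=C15 and the acetate together.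
- Merits: the end game after ring closure is shorter than in the chosen plan, the chromium chemistry tolerates the oxirane, and the ring fixes the olefin geometry.
- Weak points: it presupposes a macrocyclic 2-oxy ketone of the A2 type, with the same ring-closure problem and the same risk to C2. Ketones are reluctant acceptors. The transposition needs ionization of a tertiary allylic oxygen next to C2–H, where proton loss gives an aromatic furan, and the acid or electrophilic metal required also opens the trisubstituted oxirane.
- Comparison: the decisive step is run on the complete, most sensitive molecule. The chosen plan takes its risk at the start, on simple fragments.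

Key step: step 13

Assumption: the (S,S)-ProPhenol ligand is taken to deliver the alkynyl group to the Si face of enal 5 (R at C2); the configuration of 8 would be checked by Mosher ester analysis and the (R,R)-ligand used otherwise, with no other change.

## Steps

Step 1
Reactants: 1 prenyl acetate
Product: 2 (E)-4-hydroxy-3-methylbut-2-en-1-yl acetate
Conditions: SeO2 (0.3 equiv), t-BuOOH (aq., 3 equiv), salicylic acid (cat.), CH2Cl2, 23 °C
Reagents that add atoms: tert-butyl hydroperoxide, CC(C)(C)OO
Why: Catalytic SeO2 allylic oxidation (ene reaction, then [2,3]-sigmatropic shift) attacks the E-methyl group of a trisubstituted olefin and gives the E primary allylic alcohol; minor over-oxidized enal is separated.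

Step 2
Reactants: 2 (E)-4-hydroxy-3-methylbut-2-en-1-yl acetate
Product: 3 (E)-3-methyl-4-(triethylsilyloxy)but-2-en-1-yl acetate
Conditions: TESCl, imidazole, CH2Cl2, 0 °C
Reagents that add atoms: chlorotriethylsilane, CC[Si](Cl)(CC)CC
Why: Imidazole-promoted silylation of a primary alcohol; TES is the most acid-labile of the three silyl ethers the route carries and marks C5 for first release.

Step 3
Reactants: 3 (E)-3-methyl-4-(triethylsilyloxy)but-2-en-1-yl acetate
Product: 4 (E)-3-methyl-4-(triethylsilyloxy)but-2-en-1-ol
Conditions: i-Bu2AlH (2.2 equiv), CH2Cl2, −78 °C; aq. potassium sodium tartrate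
Reagents that add atoms: none
Why: Reductive ester cleavage by an aluminium hydride at low temperature; it avoids methanolic base, which can erode a primary TES ether.

Step 4
Reactants: 4 (E)-3-methyl-4-(triethylsilyloxy)but-2-en-1-ol
Product: 5 (E)-3-methyl-4-(triethylsilyloxy)but-2-enal
Conditions: MnO2 (excess), CH2Cl2, 23 °C
Reagents that add atoms: none
Why: MnO2 oxidation of an allylic alcohol is selective, neutral and does not isomerize the E olefin.

Step 5
Reactants: 6 propargyl alcohol
Product: 7 tert-butyl(diphenyl)(prop-2-yn-1-yloxy)silane
Conditions: TBDPSCl, imidazole, CH2Cl2, 0 → 23 °C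
Reagents that add atoms: tert-butyl(chloro)diphenylsilane, CC(C)(C)[Si](Cl)(c1ccccc1)c1ccccc1
Why: Standard silylation; the bulky, weakly Lewis-basic TBDPS ether is chosen so that the C17 oxygen is a poor leaving group in step 13 and can be removed by fluoride at the end.

Step 6
Reactants: 5 (E)-3-methyl-4-(triethylsilyloxy)but-2-enal, 7 tert-butyl(diphenyl)(prop-2-yn-1-yloxy)silane
Product: 8 (4R,5E)-1-(tert-butyldiphenylsilyloxy)-6-methyl-7-(triethylsilyloxy)hept-5-en-2-yn-4-ol (cembrane C2 carbinol, C1≡C15 alkyne)
Conditions: 7 (2.8 equiv), Me2Zn (2.9 equiv), (S,S)-ProPhenol (10 mol %), Ph3P=O (20 mol %), toluene, 0 °C; then 5, 4 °C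
Reagents that add atoms: none
Why: Catalytic asymmetric alkynylation of an aldehyde by an alkynylzinc on the dinuclear zinc complex of ProPhenol, 2,6-bis{[(S)-2-(hydroxydiphenylmethyl)pyrrolidin-1-yl]methyl}-4-methylphenol, a method suited to enals; the chiral catalyst selects the aldehyde face and sets C2 as R, with 1,2-addition only.

Step 7
Reactants: 9 geraniol
Product: 10 tert-butyl{[(2E)-3,7-dimethylocta-2,6-dien-1-yl]oxy}dimethylsilane (geranyl TBS ether)
Conditions: TBSCl, imidazole, CH2Cl2, 23 °C
Reagents that add atoms: tert-butyl(chloro)dimethylsilane, CC(C)(C)[Si](C)(C)Cl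
Why: Standard silylation; TBS at C6 is of middle lability and survives the Grignard chemistry.

Step 8
Reactants: 10 geranyl TBS ether
Product: 12 (2E,6E)-8-(tert-butyldimethylsilyloxy)-2,6-dimethylocta-2,6-dienal, via allylic alcohol 11 (not isolated)
Conditions: SeO2 (0.3 equiv), t-BuOOH, salicylic acid (cat.), CH2Cl2, 0 → 23 °C; then MnO2, CH2Cl2, 23 °C
Reagents that add atoms: tert-butyl hydroperoxide, CC(C)(C)OO
Why: SeO2 allylic oxidation is selective for the E-methyl group of the remote, more electron-rich trisubstituted olefin of geranyl ethers; MnO2 converges the alcohol/enal mixture on the E enal.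

Step 9
Reactants: 12 (2E,6E)-8-(tert-butyldimethylsilyloxy)-2,6-dimethylocta-2,6-dienal
Product: 13 tert-butyl{[(2E,6E)-3,7-dimethylnona-2,6,8-trien-1-yl]oxy}dimethylsilane
Conditions: Ph3PCH3Br, KN(SiMe3)2, THF, −78 → 0 °C
Reagents that add atoms: methyltriphenylphosphonium bromide, C[P+](c1ccccc1)(c1ccccc1)c1ccccc1.[Br-]
Why: Wittig methylenation of an enal adds C14 as a terminal vinyl carbon; no new olefin geometry arises and the existing ones are untouched.

Step 10
Reactants: 13 tert-butyl{[(2E,6E)-3,7-dimethylnona-2,6,8-trien-1-yl]oxy}dimethylsilane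
Product: 14 (3E,7E)-9-(tert-butyldimethylsilyloxy)-4,8-dimethylnona-3,7-dien-1-ol
Conditions: Sia2BH (from BH3·THF and 2-methylbut-2-ene), THF, 0 °C; then NaOH, H2O2, 0 → 23 °C
Reagents that add atoms: hydrogen peroxide, OO
Why: Hydroboration–oxidation with a bulky dialkylborane adds anti-Markovnikov to the monosubstituted terminal olefin of the diene only and leaves both trisubstituted olefins, a known route from such trienes to homoallylic alcohols.

Step 11
Reactants: 14 (3E,7E)-9-(tert-butyldimethylsilyloxy)-4,8-dimethylnona-3,7-dien-1-ol
Product: 15 {[(2E,6E)-9-bromo-3,7-dimethylnona-2,6-dien-1-yl]oxy}(tert-butyl)dimethylsilane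
Conditions: CBr4, PPh3, CH2Cl2, 0 °C
Reagents that add atoms: carbon tetrabromide, BrC(Br)(Br)Br
Why: Appel bromination of a primary alcohol by SN2 on the alkoxyphosphonium salt; the homoallylic position cannot rearrange.

Step 12
Reactants: 15 {[(2E,6E)-9-bromo-3,7-dimethylnona-2,6-dien-1-yl]oxy}(tert-butyl)dimethylsilane
Product: 16 [(3E,7E)-9-(tert-butyldimethylsilyloxy)-4,8-dimethylnona-3,7-dien-1-yl]magnesium bromide (titrated ether solution)
Conditions: Mg turnings (activated with a crystal of I2), Et2O, reflux
Reagents that add atoms: magnesium, [Mg]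
Why: Grignard formation from a primary homoallylic bromide; the allylic silyl ether and the olefins are inert to magnesium.

Step 13
Reactants: 8 (4R,5E)-1-(tert-butyldiphenylsilyloxy)-6-methyl-7-(triethylsilyloxy)hept-5-en-2-yn-4-ol, 16 [(3E,7E)-9-(tert-butyldimethylsilyloxy)-4,8-dimethylnona-3,7-dien-1-yl]magnesium bromide, 17 carbon dioxide
Product: 20 (5R)-5-[(E)-2-methyl-3-(triethylsilyloxy)prop-1-enyl]-4-[(3E,7E)-9-(tert-butyldimethylsilyloxy)-4,8-dimethylnona-3,7-dienyl]-3-[(tert-butyldiphenylsilyloxy)methyl]furan-2(5H)-one, via oxamagnesacycle 18 (not isolated), via hydroxy acid 19 (not isolated)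
Conditions: MeMgBr (1.0 equiv), Et2O–toluene, −40 °C; 16 (2.0 equiv), CuI (10 mol %), −20 → 23 °C; CO2 (1 atm), −40 → 0 °C; aq. citric acid, 0 °C
Reagents that add atoms: none
Why: MeMgBr turns 8 into its bromomagnesium alkoxide; the organocopper species formed from 16 and catalytic CuI then adds across C1≡C15 with the alkyl group on C1 and the metal on C15 on the side of the C2 oxygen, and transmetalation gives the five-membered oxamagnesacycle 18 (net anti-addition). The closest known reaction type is the copper-catalysed, alkoxide-directed anti-carbomagnesiation of secondary 2-alkyn-1-ols with primary alkyl Grignard reagents, with trapping of the chelated alkenylmagnesium by CO2 to give butenolides. CO2 inserts into the C15–Mg bond with retention, and acidification releases the (Z)-γ-hydroxy acid 19. The one ring is closed by 5-exo-trig lactonization (attack of the C2 hydroxyl on the C16 carboxyl), possible only because the chelate placed C16 cis to the C2 oxygen. No stereocentre is created; C2 keeps its R configuration because no bond to it is broken and the acidic γ-hydrogen of the butenolide appears only after the quench. The step needs regioselectivity (C14 to C1) and anti geometry, both enforced by the magnesium alkoxide chelate. It also needs the C17 oxygen to stay, which is addressed by the bulky, weakly coordinating TBDPS ether, the low copper loading and temperature, and carboxylation as soon as the alkyne is consumed.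

Step 14
Reactants: 20 butenolide
Product: 21 diol (C16 primary alcohol cis to the C2 carbinol across C1=C15; C5 OTES, C6 OTBS, C17 OTBDPS)
Conditions: i-Bu2AlH (4 equiv), CH2Cl2, −78 → −20 °C; aq. potassium sodium tartrate
Reagents that add atoms: none
Why: Aluminium hydride reduction of the lactone through the lactol to the (E)-2-ene-1,4-diol, by 1,2-reduction only; excess hydride at low temperature carries the lactol on before it can dehydrate to a furan.

Step 15
Reactants: 21 diol
Product: 22 (2R)-2-[(E)-2-methyl-3-(triethylsilyloxy)prop-1-enyl]-3-[(3E,7E)-9-(tert-butyldimethylsilyloxy)-4,8-dimethylnona-3,7-dienyl]-4-[(tert-butyldiphenylsilyloxy)methyl]-2,5-dihydrofuran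
Conditions: PPh3, DIAD, THF, 0 → 23 °C
Reagents that add atoms: none
Why: Mitsunobu cyclodehydration: the oxyphosphonium ion forms at the less hindered primary C16 hydroxyl and is displaced by the C2 hydroxyl (5-exo-tet); no bond to C2 is broken, so R is retained.

Step 16
Reactants: 22 dihydrofuran tris-silyl ether
Product: 23 C5 alcohol (TES removed; C6 OTBS and C17 OTBDPS kept)
Conditions: PPTS (cat.), MeOH–CH2Cl2, 0 °C
Reagents that add atoms: none
Why: Acid-catalysed methanolysis of a primary TES ether is much faster than that of TBS or TBDPS ethers, and this mild acid should leave the bis-allylic ring ether intact.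

Step 17
Reactants: 23 C5 alcohol
Product: 25 C5 phenyl sulfone, via allylic mesylate 24 (not isolated)
Conditions: MsCl, Et3N, THF, −20 °C; then PhSO2Na, Bu4NI (cat.), DMF, 23 °C
Reagents that add atoms: sodium benzenesulfinate, [Na+].[O-]S(=O)c1ccccc1
Why: Sulfonylation of the primary allylic alcohol and SN2 displacement by sulfur of the ambident sulfinate, the standard synthesis of allylic sulfones; a primary centre gives no allylic transposition.

Step 18
Reactants: 25 C5 phenyl sulfone
Product: 26 C6 allylic alcohol (TBS removed; C17 OTBDPS kept)
Conditions: HF·pyridine, pyridine, THF, 0 °C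
Reagents that add atoms: none
Why: Buffered fluoride cleaves a primary TBS ether well before a TBDPS ether; the medium is neither acidic enough for the ring ether nor basic enough for the sulfone.

Step 19
Reactants: 26 C6 allylic alcohol
Product: 27 (7R,8R)-7,8-epoxy C6 alcohol
Conditions: Ti(OiPr)4 (10 mol %), D-(−)-diethyl tartrate (12 mol %), t-BuOOH (anhydrous), 4 Å molecular sieves, CH2Cl2, −20 °C
Reagents that add atoms: tert-butyl hydroperoxide, CC(C)(C)OO
Why: Sharpless asymmetric epoxidation reacts only at the olefin of the allylic alcohol; with the D-tartrate ester an E-3,3-disubstituted allylic alcohol of the geraniol type gives the (2R,3R)-epoxy alcohol, here 7R,8R, by reagent control.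

Step 20
Reactants: 27 (7R,8R)-7,8-epoxy C6 alcohol
Product: 29 macrocyclic sulfone (14-membered ring closed at C5–C6; C5 epimers; C17 OTBDPS), via epoxy triflate 28 (not isolated)
Conditions: Tf2O, 2,6-lutidine, CH2Cl2, −78 °C; cold aqueous wash; then LiN(SiMe3)2 (1.05 equiv, slow addition), THF (0.001 M), −78 °C
Reagents that add atoms: none
Why: Triflation of the primary epoxy alcohol, then intramolecular α-alkylation of the lithiated allylic sulfone at the primary triflate, a known reaction type for sulfonyl carbanions including epoxy triflates; high dilution favours the 14-membered ring, and one equivalent of base at −78 °C avoids a second deprotonation at C5. The new C5 centre is removed in step 21 and its configuration is immaterial.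

Step 21
Reactants: 29 macrocyclic sulfone
Product: 30 17-O-TBDPS-deacetyl-lobophynin B
Conditions: PdCl2(dppp) (10 mol %), LiBHEt3 (2.5 equiv), THF, −20 → 0 °C
Reagents that add atoms: none
Why: Palladium-catalysed reductive desulfonylation of an allylic sulfone: zerovalent palladium ionizes C5–S to a π-allyl complex and hydride is delivered to the less hindered C5 terminus, remote from oxygenated C2, restoring E-C3=C4. No free carbanion arises next to the C2–O bond, and a hindered trisubstituted oxirane should be opened only slowly by this hydride at or below 0 °C.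

Step 22
Reactants: 30 17-O-TBDPS-deacetyl-lobophynin B
Product: 31 deacetyl-lobophynin B (C17 primary allylic alcohol)
Conditions: Bu4NF, AcOH, THF, 0 → 23 °C
Reagents that add atoms: none
Why: Fluoride desilylation buffered with acetic acid; oxirane, dihydrofuran and olefins are inert to it.

Step 23
Reactants: 31 deacetyl-lobophynin B
Product: 32 lobophynin B
Conditions: Ac2O, pyridine, DMAP (cat.), CH2Cl2, 0 °C
Reagents that add atoms: acetic anhydride, CC(=O)OC(C)=O
Why: Nucleophile-catalysed acetylation of the only hydroxyl under non-acidic conditions.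

## Compound list

1 | prenyl acetate | CC(C)=CCOC(C)=O | starting material
2 | (E)-4-hydroxy-3-methylbut-2-en-1-yl acetate | CC(=O)OC/C=C(C)/CO | intermediate
3 | (E)-3-methyl-4-(triethylsilyloxy)but-2-en-1-yl acetate | CC(=O)OC/C=C(C)/CO[Si](CC)(CC)CC | intermediate
4 | (E)-3-methyl-4-(triethylsilyloxy)but-2-en-1-ol | OC/C=C(C)/CO[Si](CC)(CC)CC | intermediate
5 | (E)-3-methyl-4-(triethylsilyloxy)but-2-enal | O=C/C=C(C)/CO[Si](CC)(CC)CC | intermediate
6 | propargyl alcohol | C#CCO | starting material
7 | tert-butyl(diphenyl)(prop-2-yn-1-yloxy)silane | C#CCO[Si](c1ccccc1)(c1ccccc1)C(C)(C)C | intermediate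
8 | (4R,5E)-1-(tert-butyldiphenylsilyloxy)-6-methyl-7-(triethylsilyloxy)hept-5-en-2-yn-4-ol | O[C@H](/C=C(C)/CO[Si](CC)(CC)CC)C#CCO[Si](c1ccccc1)(c1ccccc1)C(C)(C)C | intermediate
9 | geraniol | CC(C)=CCC/C(C)=C/CO | starting material
10 | geranyl TBS ether | CC(C)=CCC/C(C)=C/CO[Si](C)(C)C(C)(C)C | intermediate
11 | (2E,6E)-8-(tert-butyldimethylsilyloxy)-2,6-dimethylocta-2,6-dien-1-ol (not isolated) | OC/C(C)=C/CC/C(C)=C/CO[Si](C)(C)C(C)(C)C | intermediate
12 | (2E,6E)-8-(tert-butyldimethylsilyloxy)-2,6-dimethylocta-2,6-dienal | O=C/C(C)=C/CC/C(C)=C/CO[Si](C)(C)C(C)(C)C | intermediate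
13 | tert-butyl{[(2E,6E)-3,7-dimethylnona-2,6,8-trien-1-yl]oxy}dimethylsilane | C=C/C(C)=C/CC/C(C)=C/CO[Si](C)(C)C(C)(C)C | intermediate
14 | (3E,7E)-9-(tert-butyldimethylsilyloxy)-4,8-dimethylnona-3,7-dien-1-ol | OCC/C(C)=C/CC/C(C)=C/CO[Si](C)(C)C(C)(C)C | intermediate
15 | {[(2E,6E)-9-bromo-3,7-dimethylnona-2,6-dien-1-yl]oxy}(tert-butyl)dimethylsilane | BrCC/C(C)=C/CC/C(C)=C/CO[Si](C)(C)C(C)(C)C | intermediate
16 | [(3E,7E)-9-(tert-butyldimethylsilyloxy)-4,8-dimethylnona-3,7-dien-1-yl]magnesium bromide | Br[Mg]CC/C(C)=C/CC/C(C)=C/CO[Si](C)(C)C(C)(C)C | intermediate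
17 | carbon dioxide | O=C=O | starting material
18 | oxamagnesacycle: magnesium bonded to the C2 oxygen and to C15, C14 chain on C1 (not isolated) | [Mg]1O[C@H](/C=C(C)/CO[Si](CC)(CC)CC)C(CC/C(C)=C/CC/C(C)=C/CO[Si](C)(C)C(C)(C)C)=C1CO[Si](c1ccccc1)(c1ccccc1)C(C)(C)C | intermediate
19 | (Z)-γ-hydroxy acid, C16 carboxyl cis to the C2 carbinol (not isolated) | OC(=O)/C(CO[Si](c1ccccc1)(c1ccccc1)C(C)(C)C)=C(/CC/C(C)=C/CC/C(C)=C/CO[Si](C)(C)C(C)(C)C)[C@H](O)/C=C(C)/CO[Si](CC)(CC)CC | intermediate
20 | butenolide (C16 carbonyl; C5 OTES, C6 OTBS, C17 OTBDPS; 2R) | O=C1O[C@H](/C=C(C)/CO[Si](CC)(CC)CC)C(CC/C(C)=C/CC/C(C)=C/CO[Si](C)(C)C(C)(C)C)=C1CO[Si](c1ccccc1)(c1ccccc1)C(C)(C)C | intermediate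
21 | diol (C16 primary and C2 secondary hydroxyl, cis across C1=C15) | OC/C(CO[Si](c1ccccc1)(c1ccccc1)C(C)(C)C)=C(/CC/C(C)=C/CC/C(C)=C/CO[Si](C)(C)C(C)(C)C)[C@H](O)/C=C(C)/CO[Si](CC)(CC)CC | intermediate
22 | 2,5-dihydrofuran tris-silyl ether (2R) | CC(C)(C)[Si](c1ccccc1)(c1ccccc1)OCC1=C(CC/C(C)=C/CC/C(C)=C/CO[Si](C)(C)C(C)(C)C)[C@@H](/C=C(C)/CO[Si](CC)(CC)CC)OC1 | intermediate
23 | C5 alcohol | CC(C)(C)[Si](c1ccccc1)(c1ccccc1)OCC1=C(CC/C(C)=C/CC/C(C)=C/CO[Si](C)(C)C(C)(C)C)[C@@H](/C=C(C)/CO)OC1 | intermediate
24 | C5 allylic mesylate (not isolated) | CC(C)(C)[Si](c1ccccc1)(c1ccccc1)OCC1=C(CC/C(C)=C/CC/C(C)=C/CO[Si](C)(C)C(C)(C)C)[C@@H](/C=C(C)/COS(C)(=O)=O)OC1 | intermediate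
25 | C5 phenyl sulfone | CC(C)(C)[Si](c1ccccc1)(c1ccccc1)OCC1=C(CC/C(C)=C/CC/C(C)=C/CO[Si](C)(C)C(C)(C)C)[C@@H](/C=C(C)/CS(=O)(=O)c2ccccc2)OC1 | intermediate
26 | C6 allylic alcohol with C5 sulfone | CC(C)(C)[Si](c1ccccc1)(c1ccccc1)OCC1=C(CC/C(C)=C/CC/C(C)=C/CO)[C@@H](/C=C(C)/CS(=O)(=O)c2ccccc2)OC1 | intermediate
27 | (7R,8R)-7,8-epoxy C6 alcohol | CC(C)(C)[Si](c1ccccc1)(c1ccccc1)OCC1=C(CC/C(C)=C/CC[C@@]3(C)O[C@@H]3CO)[C@@H](/C=C(C)/CS(=O)(=O)c2ccccc2)OC1 | intermediate
28 | epoxy triflate (not isolated) | CC(C)(C)[Si](c1ccccc1)(c1ccccc1)OCC1=C(CC/C(C)=C/CC[C@@]3(C)O[C@@H]3COS(=O)(=O)C(F)(F)F)[C@@H](/C=C(C)/CS(=O)(=O)c2ccccc2)OC1 | intermediate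
29 | macrocyclic sulfone (C5 epimers, 17-O-TBDPS) | CC(C)(C)[Si](c1ccccc1)(c1ccccc1)OCC1=C2CC/C(C)=C/CC[C@@]3(C)O[C@@H]3CC(S(=O)(=O)c4ccccc4)/C(C)=C/[C@H]2OC1 | intermediate
30 | 17-O-TBDPS-deacetyl-lobophynin B | CC(C)(C)[Si](c1ccccc1)(c1ccccc1)OCC1=C2CC/C(C)=C/CC[C@@]3(C)O[C@@H]3CC/C(C)=C/[C@H]2OC1 | intermediate
31 | deacetyl-lobophynin B | OCC1=C2CC/C(C)=C/CC[C@@]3(C)O[C@@H]3CC/C(C)=C/[C@H]2OC1 | intermediate
32 | lobophynin B | CC(=O)OCC1=C2CC/C(C)=C/CC[C@@]3(C)O[C@@H]3CC/C(C)=C/[C@H]2OC1 | target

## Step count and least certain steps

Total: 23 steps. Longest linear sequence: 17 steps (9 → 10 → 12 → 13 → 14 → 15 → 16 → 20 → 21 → 22 → 23 → 25 → 26 → 27 → 29 → 30 → 31 → 32).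

**Step 13 (key step).** The most likely failure is loss of the C17 oxygen by copper-mediated SN2′ substitution or β-elimination from the C15-metal intermediate, which would lead to an allenyl carbinol. The regiochemistry of that pathway is the same as that of the desired addition, so the chelate cannot prevent it. A second risk is slow carbometalation of an internal alkyne by a primary alkylcopper, leaving protonated material after the quench. The fallback sets out from 5 and 16 and returns to the route at 20, with C16 taken from a propiolate instead of CO2: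
- zinc–ProPhenol addition of methyl propiolate to 5 gives methyl (4R,5E)-4-hydroxy-6-methyl-7-(triethylsilyloxy)hept-5-en-2-ynoate F1;
- after deprotonation with MeMgBr, the organocopper reagent from 16 and CuBr·SMe2 adds syn across the ynoate at −78 °C (alkyl to C1), the alkenylcopper is trapped with I2, and lactonization on work-up gives the 3-iodobutenolide F2;
- Stille coupling of F2 with (tributylstannyl)methanol under Pd(PPh3)4 gives the 3-(hydroxymethyl)butenolide F3;
- silylation with TBDPSCl and imidazole gives 20.

No oxygen leaving group is present beside the alkyne in this sequence.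

**Step 20.** Ring closure may lose to intermolecular alkylation, and the triflate may decompose before it is used. Excess base can deprotonate C5 a second time, with opening of the oxirane to a cyclopropane. On warming, the allyl sulfone anion can expel the C2 oxygen. The fallback sets out from 27 and returns at 29. I2, PPh3 and imidazole convert 27 into the isolable epoxy iodide F4, which can be purified and then cyclized in a separate operation with LiN(SiMe3)2 in THF–DMPU at −78 → −40 °C at 0.001 M. The slower electrophile allows controlled addition of base to pure substrate.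

**Step 21.** The π-allyl intermediate may take up hydride at C3 as well as C5 (migration of the olefin to C4=C5) or lose the E geometry, and the hydride may open the oxirane. The fallback sets out from 29 and returns at 30. It abandons palladium for single-electron cleavage with sodium amalgam, Na(Hg), and Na2HPO4 in MeOH–THF at −20 °C. The protic medium protonates the allyl anion at once, and alkoxy groups are normally retained under these conditions. No new compound is formed on the way.

**Step 6.** A non-activated alkyne may give low conversion with the enal, facial selectivity may be insufficient, and the sense of induction is an assumption. The fallback sets out from 5 and 7 and returns at 8. The lithium acetylide of 7 (n-BuLi, THF, −78 °C) adds to 5 to give the racemic carbinol F5. MnO2 oxidizes it to the ynone F6. Midland reduction with (R)-Alpine-Borane, in which the alkyne acts as the small group, gives 8 with the R configuration.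

**Step 15.** Activation of the bis-allylic C2 hydroxyl in place of the primary one would lead to ionization, SN2′ products and loss of configuration at C2. The fallback sets out from 21 and returns at 22. Selective chlorination of the primary allylic hydroxyl (MsCl, 2,4,6-collidine, LiCl, DMF, 0 °C) gives the allylic chloride F7. KOt-Bu in THF at 0 °C then closes the ring by Williamson displacement at C16, again without touching the C2–O bond.

## Further compounds

F1 | step 13 | methyl (4R,5E)-4-hydroxy-6-methyl-7-(triethylsilyloxy)hept-5-en-2-ynoate | COC(=O)C#C[C@H](O)/C=C(C)/CO[Si](CC)(CC)CC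
F2 | step 13 | 3-iodobutenolide (iodine on C15; C5 OTES, C6 OTBS) | O=C1O[C@H](/C=C(C)/CO[Si](CC)(CC)CC)C(CC/C(C)=C/CC/C(C)=C/CO[Si](C)(C)C(C)(C)C)=C1I
F3 | step 13 | 3-(hydroxymethyl)butenolide (free C17 hydroxyl) | O=C1O[C@H](/C=C(C)/CO[Si](CC)(CC)CC)C(CC/C(C)=C/CC/C(C)=C/CO[Si](C)(C)C(C)(C)C)=C1CO
F4 | step 20 | epoxy iodide (iodine on C6) | CC(C)(C)[Si](c1ccccc1)(c1ccccc1)OCC1=C(CC/C(C)=C/CC[C@@]3(C)O[C@@H]3CI)[C@@H](/C=C(C)/CS(=O)(=O)c2ccccc2)OC1
F0 | step 21 | none | none
F5 | step 6 | racemic (E)-1-(tert-butyldiphenylsilyloxy)-6-methyl-7-(triethylsilyloxy)hept-5-en-2-yn-4-ol | OC(/C=C(C)/CO[Si](CC)(CC)CC)C#CCO[Si](c1ccccc1)(c1ccccc1)C(C)(C)C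
F6 | step 6 | (E)-1-(tert-butyldiphenylsilyloxy)-6-methyl-7-(triethylsilyloxy)hept-5-en-2-yn-4-one | O=C(/C=C(C)/CO[Si](CC)(CC)CC)C#CCO[Si](c1ccccc1)(c1ccccc1)C(C)(C)C
F7 | step 15 | C16 allylic chloride with free C2 hydroxyl | ClC/C(CO[Si](c1ccccc1)(c1ccccc1)C(C)(C)C)=C(/CC/C(C)=C/CC/C(C)=C/CO[Si](C)(C)C(C)(C)C)[C@H](O)/C=C(C)/CO[Si](CC)(CC)CC
A1 | alternative 1 | seco cyclopropanol with E-vinyl iodide at C12 | OC1(CC1)[C@H](O[Si](C)(C)C(C)(C)C)/C=C(C)/CC[C@H]1O[C@]1(C)CC/C=C(/I)C
A2 | alternative 1 | 14-membered 2-silyloxy ketone | O=C1CC/C(C)=C/CC[C@@]2(C)O[C@@H]2CC/C(C)=C/[C@H]1O[Si](C)(C)C(C)(C)C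
A3 | alternative 2 | α-chloro ketone half with C1 enol triflate and C17 methyl ester | CC(=O)[C@@H](Cl)CC/C(C)=C/[C@H]1OCC(C(=O)OC)=C1OS(=O)(=O)C(F)(F)F
A4 | alternative 2 | (E)-4-methylhexa-3,5-dienylmagnesium bromide | Br[Mg]CC/C=C(C)/C=C
A5 | alternative 2 | seco-epoxide with terminal vinyl group and C1 enol triflate | C=C/C(C)=C/CC[C@@]1(C)O[C@@H]1CC/C(C)=C/[C@H]1OCC(C(=O)OC)=C1OS(=O)(=O)C(F)(F)F
A6 | alternative 3 | 2-bromoallyl ether of the macrocyclic 2-hydroxy ketone | O=C1CC/C(C)=C/CC[C@@]2(C)O[C@@H]2CC/C(C)=C/[C@H]1OCC(Br)=C
A7 | alternative 3 | fused 3-methylenetetrahydrofuran-4-ol | O[C@]12CC/C(C)=C/CC[C@@]3(C)O[C@@H]3CC/C(C)=C/[C@H]1OCC2=C
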